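**Retrosynthetic overview**
1. Target 16 is cut in one stroke to the monocyclic alkynyl cyclodecane-1,6-dione 12 plus 2-(diethoxyphosphoryl)acetic acid 13. The last step makes the butenolide O1–C5 bond (gold-carbene O–H insertion), the butenolide C3=C4 bond (Horner–Wadsworth–Emmons) and the ring-fusion bond C3a–C8a (transannular aldol).
2. Enabling feature: the β-ketol C8a(OH)–C3a(H)–C4(=O) straddling the 5/7 ring fusion is a transannular-aldol retron, and because C1 and C5 are quaternary the ten-membered 1,6-dione has only two enolisable CH2 groups (C3a, C8). The butenolide β-carbon and its OCH2 are the two carbons of a terminal alkyne.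
3. 12 comes from ozonolysis of the tetrasubstituted ring-fusion alkene of octalinol 11 (6/6 bicycle → ten-membered ring → 5/7 bicycle).
4. 11 comes from CBS reduction, gem-dimethylation and Robinson annulation on silyl enol ether 5, which comes from anti-selective cuprate addition of a masked butynyl chain to (R)-3,4-dimethylcyclohexenone 3, made from bought enone 1.
5. Ring order: cyclohexane (bought) → second six-membered ring → ten-membered ring → butenolide, cyclopentane and cycloheptanone together. Stereocentres: one bought, the quaternary one relayed from it, the carbinol set by catalyst, the two ring-fusion centres relayed in the key step.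

Key step: step 7

Assumption: (R)-4-methylcyclohex-2-en-1-one (1) is purchased as the single enantiomer; locants quoted for 16 and its seco-precursors are those of the azulenone/furanone name of 16.

Step 1
Reactants: 1 (R)-4-methylcyclohex-2-en-1-one
Product: 3 (R)-3,4-dimethylcyclohex-2-en-1-one, via silyl enol ether 2 (not isolated)
Conditions: MeMgBr, CuBr·SMe2 (10 mol %), TMSCl, THF, −78 °C; then Pd(OAc)2 (10 mol %), O2 (1 atm), DMSO, 25 °C
Reagents that add atoms: methylmagnesium bromide, C[Mg]Br; chlorotrimethylsilane, C[Si](C)(C)Cl (its SiMe3 group is carried by 2 only)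
Why: Copper-catalysed, TMSCl-accelerated 1,4-addition should give the regiodefined silyl enol ether 2 (methyl anti to the C4 methyl, a centre that is erased again), and Saegusa–Ito dehydrosilylation should reinstall the C2=C3 double bond toward the methylated carbon without touching the bought C4 stereocentre.

Step 2
Reactants: 3 (R)-3,4-dimethylcyclohex-2-en-1-one; 4 (4-bromobut-1-yn-1-yl)trimethylsilane
Product: 5 {[(3S,4R)-3,4-dimethyl-3-[4-(trimethylsilyl)but-3-yn-1-yl]cyclohex-1-en-1-yl]oxy}trimethylsilane
Conditions: 4, Mg, THF, 40 °C; then 3, CuBr·SMe2 (20 mol %), TMSCl, HMPA, THF, −78 → −40 °C; Et3N, pentane work-up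
Reagents that add atoms: (4-bromobut-1-yn-1-yl)trimethylsilane (4), C[Si](C)(C)C#CCCBr; chlorotrimethylsilane, C[Si](C)(C)Cl
Why: Copper-catalysed conjugate addition of the Grignard reagent from 4 to the β,β-disubstituted enone should create the quaternary centre with the chain entering anti to the neighbouring C4 methyl (substrate control, the two methyls end up cis), the enolate being trapped regiospecifically on the neopentyl side while the C-silyl group masks the acetylenic C–H.

Step 3
Reactants: 5 {[(3S,4R)-3,4-dimethyl-3-[4-(trimethylsilyl)but-3-yn-1-yl]cyclohex-1-en-1-yl]oxy}trimethylsilane; 6 but-3-en-2-one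
Product: 8 (5S,6R)-5-(but-3-yn-1-yl)-5,6-dimethyl-4,4a,5,6,7,8-hexahydronaphthalen-2(3H)-one, via diketone 7 (not isolated)
Conditions: 6, BF3·OEt2, i-PrOH, CH2Cl2, −78 °C; then KOH, MeOH, 65 °C
Reagents that add atoms: but-3-en-2-one (6), CC(=O)C=C
Why: Robinson annulation in two stages, a Lewis acid-promoted Mukaiyama–Michael addition of the regiodefined enol ether at its neopentyl carbon followed by base-mediated aldol condensation, with methanolic hydroxide also cleaving the alkynyl C–Si bond; the ring-fusion CH formed here is of no consequence because it becomes sp2 in step 4.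

Step 4
Reactants: 8 (5S,6R)-5-(but-3-yn-1-yl)-5,6-dimethyl-4,4a,5,6,7,8-hexahydronaphthalen-2(3H)-one
Product: 10 (5S,6R)-5-(but-3-yn-1-yl)-1,1,5,6-tetramethyl-3,4,5,6,7,8-hexahydronaphthalen-2(1H)-one, via β,γ-enone 9 (not isolated)
Conditions: t-BuOK (3 equiv), t-BuOH/THF, 25 °C, then MeI (6 equiv), 0 → 25 °C; then p-TsOH·H2O (20 mol %), PhH, 80 °C
Reagents that add atoms: iodomethane, CI
Why: Deconjugative α,α-dimethylation through the extended dienolate (the classical t-BuOK/MeI gem-dimethylation of Δ4-3-keto decalins) should give the β,γ-enone, and acid-catalysed alkene equilibration should then move the C=C, which the new quaternary C1 keeps from reconjugating, into the tetrasubstituted ring-fusion position as the thermodynamic sink; in t-BuOH the acetylenic C–H should not be deprotonated to a relevant extent.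

Step 5
Reactants: 10 (5S,6R)-5-(but-3-yn-1-yl)-1,1,5,6-tetramethyl-3,4,5,6,7,8-hexahydronaphthalen-2(1H)-one
Product: 11 (2R,5S,6R)-5-(but-3-yn-1-yl)-1,1,5,6-tetramethyl-1,2,3,4,5,6,7,8-octahydronaphthalen-2-ol
Conditions: (S)-Me-CBS (20 mol %), catecholborane (1.8 equiv), toluene, −40 → −20 °C
Reagents that add atoms: none
Why: Corey–Bakshi–Shibata reduction under catalyst control: with the α-quaternary carbon as large and the CH2 as small substituent the (S)-oxazaborolidine should deliver hydride to the face that gives the (R)-carbinol, the remote centres exerting no bias, and catecholborane at low temperature should leave alkyne and tetrasubstituted alkene untouched.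

Step 6
Reactants: 11 (2R,5S,6R)-5-(but-3-yn-1-yl)-1,1,5,6-tetramethyl-1,2,3,4,5,6,7,8-octahydronaphthalen-2-ol
Product: 12 (2S,3R,8R)-2-(but-3-yn-1-yl)-8-hydroxy-2,3,7,7-tetramethylcyclodecane-1,6-dione
Conditions: O3, CH2Cl2/MeOH (4:1), −78 °C (Sudan Red 7B end point); then Me2S, −78 → 25 °C
Reagents that add atoms: ozone, [O-][O+]=O
Why: Ozonolysis with reductive work-up: the electron-rich tetrasubstituted alkene should react far faster than the terminal alkyne, and cleavage of the ring-fusion C=C turns the bicycle into the ten-membered 1,6-dione without touching a stereocentre.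

Step 7
Reactants: 12 (2S,3R,8R)-2-(but-3-yn-1-yl)-8-hydroxy-2,3,7,7-tetramethylcyclodecane-1,6-dione; 13 2-(diethoxyphosphoryl)acetic acid
Product: 16 (2R,3aS,5S,6R,8aS)-2,8a-dihydroxy-1,1,5,6-tetramethyl-5-[2-(5-oxo-2,5-dihydrofuran-3-yl)ethyl]octahydroazulen-4(1H)-one, via phosphonoacetoxy ketone 14 (not isolated), via butenolide dione 15 (not isolated)
Conditions: Mor-DalPhosAuNTf2 (5 mol %), 8-methylquinoline N-oxide (1.5 equiv), 13 (1.5 equiv), PhCl, 25 °C; then K2CO3 (5 equiv), 18-crown-6 (1 equiv), same flask, 25 → 40 °C
Reagents that add atoms: 2-(diethoxyphosphoryl)acetic acid (13), CCOP(=O)(CC(=O)O)OCC; 8-methylquinoline N-oxide, Cc1cccc2ccc[n+]([O-])c12 (its oxygen is carried by 14 only)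
Why: The N-oxide should add to the gold-activated terminal alkyne at its internal carbon, N–O cleavage giving an α-oxo gold carbene at the terminal carbon into which the carboxylic O–H of 13 inserts (CH2–O bond, 14); carbonate then forms the phosphonate carbanion, whose intramolecular Horner–Wadsworth–Emmons reaction with the new side-chain ketone gives the butenolide C=C (15), and the same base enolises the C4 ketone toward its only CH2 (C3a), which adds across the ten-membered ring to the C8a carbonyl. The closest known reaction types are gold-catalysed alkyne oxidation with carboxylic-acid capture of the α-oxo carbene, the phosphonoacetate (HWE) butenolide annulation of α-acyloxy ketones, and the base-mediated transannular aldol of cyclodecane-1,6-diones. The butenolide closes by 5-exo-trig attack of the carbanion on the ketone followed by phosphate elimination; the cyclopentane closes 5-(enolexo)-exo-trig and, in the same bond formation, the cycloheptanone 7-(enolendo)-exo-trig. The two new stereocentres (carbinol C8a, ring-fusion C3a) should be set under thermodynamic control, since the aldol is reversible and C3a enolisable: only the isomer with the new tertiary OH cis to the C2 hydroxyl and syn to the C4 acyl group (trans ring fusion) can form both intramolecular hydrogen bonds in the non-polar medium, so the CBS-set carbinol relays its configuration to both centres while C5 and C6 stay untouched. The step needs (i) carbene capture by the acid and not by ring C=O or OH, secured by the tempered P,N-ligated carbene and the excess of acid, (ii) olefination before any ketone-enolate chemistry, secured by the roughly seven pKa units between phosphonate and ketone, which removes the side-chain ketone before a ring enolate can add to it, and (iii) aldol regiochemistry, secured by the two quaternary α-carbons that leave only C3a and C8 enolisable, the closure used placing the smaller substituent set (OH, Me2) on the cyclopentane and attacking the less hindered, β-oxygen-activated carbonyl.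

**Compound list**
1 | (R)-4-methylcyclohex-2-en-1-one | C[C@@H]1CCC(=O)C=C1 | starting material
2 | {[(3S,4R)-3,4-dimethylcyclohex-1-en-1-yl]oxy}trimethylsilane | C[C@@H]1CCC(=C[C@H]1C)O[Si](C)(C)C | intermediate
3 | (R)-3,4-dimethylcyclohex-2-en-1-one | C[C@@H]1CCC(=O)C=C1C | intermediate
4 | (4-bromobut-1-yn-1-yl)trimethylsilane | C[Si](C)(C)C#CCCBr | starting material
5 | {[(3S,4R)-3,4-dimethyl-3-[4-(trimethylsilyl)but-3-yn-1-yl]cyclohex-1-en-1-yl]oxy}trimethylsilane | C[C@@H]1CCC(O[Si](C)(C)C)=C[C@@]1(C)CCC#C[Si](C)(C)C | intermediate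
6 | but-3-en-2-one | CC(=O)C=C | starting material
7 | (3S,4R)-3,4-dimethyl-2-(3-oxobutyl)-3-[4-(trimethylsilyl)but-3-yn-1-yl]cyclohexan-1-one (both C2 epimers) | C[C@@H]1CCC(=O)C(CCC(C)=O)[C@@]1(C)CCC#C[Si](C)(C)C | intermediate
8 | (5S,6R)-5-(but-3-yn-1-yl)-5,6-dimethyl-4,4a,5,6,7,8-hexahydronaphthalen-2(3H)-one (C4a epimers) | C[C@@H]1CCC2=CC(=O)CCC2[C@@]1(C)CCC#C | intermediate
9 | (5S,6R)-5-(but-3-yn-1-yl)-1,1,5,6-tetramethyl-3,4,4a,5,6,7-hexahydronaphthalen-2(1H)-one (C4a epimers) | C[C@@H]1CC=C2C(C)(C)C(=O)CCC2[C@@]1(C)CCC#C | intermediate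
10 | (5S,6R)-5-(but-3-yn-1-yl)-1,1,5,6-tetramethyl-3,4,5,6,7,8-hexahydronaphthalen-2(1H)-one | C[C@@H]1CCC2=C(CCC(=O)C2(C)C)[C@@]1(C)CCC#C | intermediate
11 | (2R,5S,6R)-5-(but-3-yn-1-yl)-1,1,5,6-tetramethyl-1,2,3,4,5,6,7,8-octahydronaphthalen-2-ol | C[C@@H]1CCC2=C(CC[C@@H](O)C2(C)C)[C@@]1(C)CCC#C | intermediate
12 | (2S,3R,8R)-2-(but-3-yn-1-yl)-8-hydroxy-2,3,7,7-tetramethylcyclodecane-1,6-dione | C[C@@H]1CCC(=O)C(C)(C)[C@H](O)CCC(=O)[C@@]1(C)CCC#C | intermediate
13 | 2-(diethoxyphosphoryl)acetic acid | CCOP(=O)(CC(=O)O)OCC | starting material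
14 | 4-[(1S,5R,10R)-5-hydroxy-1,6,6,10-tetramethyl-2,7-dioxocyclodecyl]-2-oxobutyl 2-(diethoxyphosphoryl)acetate | C[C@@H]1CCC(=O)C(C)(C)[C@H](O)CCC(=O)[C@@]1(C)CCC(=O)COC(=O)CP(=O)(OCC)OCC | intermediate
15 | 4-{2-[(1S,5R,10R)-5-hydroxy-1,6,6,10-tetramethyl-2,7-dioxocyclodecyl]ethyl}furan-2(5H)-one | C[C@@H]1CCC(=O)C(C)(C)[C@H](O)CCC(=O)[C@@]1(C)CCC1=CC(=O)OC1 | intermediate
16 | (2R,3aS,5S,6R,8aS)-2,8a-dihydroxy-1,1,5,6-tetramethyl-5-[2-(5-oxo-2,5-dihydrofuran-3-yl)ethyl]octahydroazulen-4(1H)-one | C[C@@H]1CC[C@]2(O)[C@H](C[C@@H](O)C2(C)C)C(=O)[C@@]1(C)CCC1=CC(=O)OC1 | target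

**Step count**
Total: 7 steps (steps 1, 3, 4 and 7 are telescoped). Longest linear sequence: 7 steps, from 1 to 16.

**Steps most likely to fail**

Step 7. What may go wrong:
- the α-oxo gold carbene is intercepted by a ring carbonyl or the free hydroxyl, or the alkyne is over-oxidised, before the acid captures it;
- the transannular aldol closes in the other sense (enolisation at C8 and attack on the C4 carbonyl), settles at another ring-fusion configuration, or the β-ketol dehydrates.

Fallback (sets out from 11, passes through 15, returns at 16): the butenolide is built on the bicyclic stage by the classical halo-ketone route and the aldol is run as a separate, templated event. NBS with catalytic AgNO3 in acetone should convert the terminal alkyne of 11 into the 1-bromoalkyne F1. Gold(I)-catalysed hydration in wet 1,2-dichloroethane should give the bromomethyl ketone F2. The potassium salt of 13 (K2CO3, 18-crown-6, MeCN) should displace bromide to give the phosphonoacetate ester F3, which under the same base should undergo the intramolecular HWE reaction to the butenolide octalin F4. Ozonolysis of F4, sparing the electron-poor butenolide alkene, should give 15. Compound 15 is then equilibrated with catalytic DBU in toluene in the presence of PhB(OH)2 and 4 Å sieves, so that only the aldol isomer carrying the cis-1,3-diol is drained off as the cyclic phenylboronate F5. Transesterification with pinacol should release 16.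

Step 4. What may go wrong: alkylation through the cross-conjugated C3 enolate or on oxygen, partial methylation of the acetylide, and incomplete migration of the double bond to the ring fusion (or skeletal rearrangement) under acid.

Fallback (sets out from 5, returns at 10): the gem-dimethyl group is brought in with the annulation partner. Mukaiyama–Michael addition of 5 to 4-methylpent-1-en-3-one (BF3·OEt2, i-PrOH, CH2Cl2, −78 °C) should give the isopropyl diketone F6. Acid-mediated aldol cyclodehydration (p-TsOH, PhH, water separator), in which the tetrasubstituted enol of the isopropyl ketone attacks the ring ketone and water is lost away from the new quaternary carbon, should give the silylalkynyl β,γ-enone F7. K2CO3 in MeOH should remove the alkynyl silyl group to give 10.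

Step 6. What may go wrong: at the alkene shielded by two quaternary neighbours, oxygen-atom transfer (epoxide formation) can compete with cycloaddition of ozone; prolonged exposure attacks the alkyne; and the dione can undergo premature, uncontrolled transannular aldol and dehydration on work-up or on silica.

Fallback (sets out from 11, returns at 12): two-stage cleavage. Epoxidation (mCPBA, NaHCO3, CH2Cl2, 0 °C) should give the ring-fusion epoxide F8. Periodic acid (H5IO6, THF/H2O) should open the epoxide to the diol and cleave it in situ to 12.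

**Further compounds**
F1 | step 7 | (2R,5S,6R)-5-(4-bromobut-3-yn-1-yl)-1,1,5,6-tetramethyl-1,2,3,4,5,6,7,8-octahydronaphthalen-2-ol | C[C@@H]1CCC2=C(CC[C@@H](O)C2(C)C)[C@@]1(C)CCC#CBr
F2 | step 7 | 1-bromo-4-[(1S,2R,6R)-6-hydroxy-1,2,5,5-tetramethyl-1,2,3,4,5,6,7,8-octahydronaphthalen-1-yl]butan-2-one | C[C@@H]1CCC2=C(CC[C@@H](O)C2(C)C)[C@@]1(C)CCC(=O)CBr
F3 | step 7 | 4-[(1S,2R,6R)-6-hydroxy-1,2,5,5-tetramethyl-1,2,3,4,5,6,7,8-octahydronaphthalen-1-yl]-2-oxobutyl 2-(diethoxyphosphoryl)acetate | C[C@@H]1CCC2=C(CC[C@@H](O)C2(C)C)[C@@]1(C)CCC(=O)COC(=O)CP(=O)(OCC)OCC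
F4 | step 7 | 4-{2-[(1S,2R,6R)-6-hydroxy-1,2,5,5-tetramethyl-1,2,3,4,5,6,7,8-octahydronaphthalen-1-yl]ethyl}furan-2(5H)-one | C[C@@H]1CCC2=C(CC[C@@H](O)C2(C)C)[C@@]1(C)CCC1=CC(=O)OC1
F5 | step 7 | cyclic phenylboronate of 16 (boron bridging the C2 and C8a oxygens) | C[C@@H]1CC[C@]2(OB(c3ccccc3)O4)[C@H](C[C@@H]4C2(C)C)C(=O)[C@@]1(C)CCC1=CC(=O)OC1
F6 | step 4 | (3S,4R)-3,4-dimethyl-2-(4-methyl-3-oxopentyl)-3-[4-(trimethylsilyl)but-3-yn-1-yl]cyclohexan-1-one (both C2 epimers) | C[C@@H]1CCC(=O)C(CCC(=O)C(C)C)[C@@]1(C)CCC#C[Si](C)(C)C
F7 | step 4 | (5S,6R)-1,1,5,6-tetramethyl-5-[4-(trimethylsilyl)but-3-yn-1-yl]-3,4,5,6,7,8-hexahydronaphthalen-2(1H)-one | C[C@@H]1CCC2=C(CCC(=O)C2(C)C)[C@@]1(C)CCC#C[Si](C)(C)C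
F8 | step 6 | (2R,5S,6R)-5-(but-3-yn-1-yl)-4a,8a-epoxy-1,1,5,6-tetramethyldecahydronaphthalen-2-ol (either epoxide face) | C[C@@H]1CCC23OC2(CC[C@@H](O)C3(C)C)[C@@]1(C)CCC#C
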